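**Retrosynthetic overview**

1. Rings are lettered A to G in the order of the target SMILES and each is numbered from its first-written atom. Ring C carries oxygen on C1, C3, C4, C5 and C6 and hydrogen only on C2. This is the pattern obtained when the four carbons of a squarate (C1, C6, C5, C4) are joined to a 1-methoxyvinyl unit (C3, C2) through a new C1–C2 bond.
2. Target 30 ⇐ BBr3 demethylation of 29 ⇐ two rounds of copper-catalysed etherification with 4-bromo-3,5-dimethoxybenzaldehyde followed by Baeyer–Villiger oxidation, which add ring B and then ring A to the ring C phenol 23.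
3. 23 ⇐ thermal ring expansion of cyclobutenone 20, which closes ring C (the only ring built; all others are purchased arenes).
4. 20 ⇐ 1-methoxyvinyllithium + aryl methyl squarate 16 ⇐ squaryl dichloride, methanol and the D–E–F–G phenol 12.
5. 12 ⇐ three rounds of the same etherification/Baeyer–Villiger pair starting from 3,4,5-trimethoxyphenol (ring G); order of rings: G, F, E, D joined, C formed, then B and A.

Key step: step 10

Remark: the target has no stereocentre; 20 is made and used as the racemate and its single stereocentre disappears in step 10. "Ar" denotes phenol 12 without its OH group. Compounds 2 and 6 are taken as catalogue chemicals (6 is otherwise one bromination away from 3,5-dimethoxybenzaldehyde).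

**Route**

Step 1
Reactants: 1 3,4,5-trimethoxyphenol; 2 4-bromo-3,5-dimethoxybenzaldehyde
Product: 3 3,5-dimethoxy-4-(3,4,5-trimethoxyphenoxy)benzaldehyde
Conditions: CuI (10 mol %), picolinic acid (20 mol %), K3PO4, DMSO, 90 °C
Reagents that add atoms: none
Why: Ullmann-type copper-catalysed diaryl ether synthesis in which the unhindered, electron-rich phenoxide of 1 should couple with bromide 2, whose para formyl group activates the C–Br bond despite the two flanking methoxy groups.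

Step 2
Reactants: 3 3,5-dimethoxy-4-(3,4,5-trimethoxyphenoxy)benzaldehyde
Product: 5 3,5-dimethoxy-4-(3,4,5-trimethoxyphenoxy)phenol, via aryl formate 4 (not isolated)
Conditions: mCPBA, CH2Cl2, 0 °C → rt; then K2CO3 (cat.), MeOH, rt
Reagents that add atoms: mCPBA, OOC(=O)c1cccc(Cl)c1
Why: Baeyer–Villiger oxidation in which the electron-rich aryl group (para aryloxy donor) should migrate to give formate 4, which methanolysis cleaves to the phenol, as in the standard conversion of 3,4,5-trimethoxybenzaldehyde into its phenol.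

Step 3
Reactants: 5 3,5-dimethoxy-4-(3,4,5-trimethoxyphenoxy)phenol; 6 2-bromo-3,5-dimethoxybenzaldehyde
Product: 7 2-[3,5-dimethoxy-4-(3,4,5-trimethoxyphenoxy)phenoxy]-3,5-dimethoxybenzaldehyde
Conditions: CuI (10 mol %), picolinic acid (20 mol %), K3PO4, DMSO, 90 °C
Reagents that add atoms: none
Why: Ullmann-type etherification of an ortho-formyl aryl bromide, a substrate class that should couple readily with unhindered phenols because the carbonyl group activates the adjacent C–Br bond.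

Step 4
Reactants: 7 2-[3,5-dimethoxy-4-(3,4,5-trimethoxyphenoxy)phenoxy]-3,5-dimethoxybenzaldehyde
Product: 9 2-[3,5-dimethoxy-4-(3,4,5-trimethoxyphenoxy)phenoxy]-3,5-dimethoxyphenol, via aryl formate 8 (not isolated)
Conditions: mCPBA, CH2Cl2, 0 °C → rt; then K2CO3 (cat.), MeOH, rt
Reagents that add atoms: mCPBA, OOC(=O)c1cccc(Cl)c1
Why: Baeyer–Villiger oxidation in which the ortho aryloxy donor should favour aryl over hydride migration, as in the known conversion of 2,3-dialkoxybenzaldehydes into the corresponding phenols.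

Step 5
Reactants: 9 2-[3,5-dimethoxy-4-(3,4,5-trimethoxyphenoxy)phenoxy]-3,5-dimethoxyphenol; 2 4-bromo-3,5-dimethoxybenzaldehyde
Product: 10 4-{2-[3,5-dimethoxy-4-(3,4,5-trimethoxyphenoxy)phenoxy]-3,5-dimethoxyphenoxy}-3,5-dimethoxybenzaldehyde
Conditions: CuI (20 mol %), picolinic acid (40 mol %), K3PO4, DMSO, 100 °C
Reagents that add atoms: none
Why: Ullmann-type etherification under conditions suited to ortho-substituted phenols, in which the formyl-activated bromide should accept the phenoxide of 9, which carries one ortho aryloxy group.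

Step 6
Reactants: 10 4-{2-[3,5-dimethoxy-4-(3,4,5-trimethoxyphenoxy)phenoxy]-3,5-dimethoxyphenoxy}-3,5-dimethoxybenzaldehyde
Product: 12 4-{2-[3,5-dimethoxy-4-(3,4,5-trimethoxyphenoxy)phenoxy]-3,5-dimethoxyphenoxy}-3,5-dimethoxyphenol (ArOH), via aryl formate 11 (not isolated)
Conditions: mCPBA, CH2Cl2, 0 °C → rt; then K2CO3 (cat.), MeOH, rt
Reagents that add atoms: mCPBA, OOC(=O)c1cccc(Cl)c1
Why: Baeyer–Villiger oxidation and formate methanolysis of the same 4-aryloxy-3,5-dimethoxybenzaldehyde type as in step 2.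

Step 7
Reactants: 13 squaric acid (3,4-dihydroxycyclobut-3-ene-1,2-dione)
Product: 14 3,4-dichlorocyclobut-3-ene-1,2-dione (squaryl dichloride)
Conditions: (COCl)2, DMF (cat.), CH2Cl2, reflux
Reagents that add atoms: oxalyl chloride, ClC(=O)C(Cl)=O
Why: Vilsmeier-type chlorodehydroxylation of a vinylogous carboxylic acid, the known preparation of squaryl dichloride.

Step 8
Reactants: 14 3,4-dichlorocyclobut-3-ene-1,2-dione; 12 ArOH
Product: 16 3-(ArO)-4-methoxycyclobut-3-ene-1,2-dione, via 3-chloro-4-methoxycyclobut-3-ene-1,2-dione 15 (not isolated)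
Conditions: 14 (1.5 equiv), MeOH (1.5 equiv), CH2Cl2, −40 → 0 °C, N2 sweep; then 12, i-Pr2NEt, −40 → 0 °C
Reagents that add atoms: methanol, CO
Why: two successive addition–elimination reactions of a vinylogous acid chloride, in which the first chloride of 14 should be displaced by methanol much faster than the second and the remaining chloride of 15 is then displaced by the phenoxide of 12 in preference to methoxide.

Step 9
Reactants: 16 3-(ArO)-4-methoxycyclobut-3-ene-1,2-dione; 17 methyl vinyl ether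
Product: 20 racemic 2-(ArO)-3,4-dimethoxy-4-(1-methoxyvinyl)cyclobut-2-en-1-one, via 1-methoxyvinyllithium 18 (not isolated), via lithium alkoxide 19 (not isolated)
Conditions: 17, t-BuLi, THF, −78 → 0 °C; then 16, THF, −78 °C; then MeOTf, −78 → 0 °C; aq NaHCO3 work-up
Reagents that add atoms: methyl triflate, COS(=O)(=O)C(F)(F)F
Why: 1,2-addition of an organolithium to a squarate carbonyl and O-methylation of the lithium alkoxide with methyl triflate, in which attack is expected at the carbonyl next to the methoxy-bearing carbon because that carbonyl is conjugated with the weaker aryloxy donor and is the less shielded one; the new quaternary centre forms as a racemate, which is of no consequence since step 10 removes it.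

Step 10
Reactants: 20 racemic 2-(ArO)-3,4-dimethoxy-4-(1-methoxyvinyl)cyclobut-2-en-1-one
Product: 23 2-(ArO)-3,4,5-trimethoxyphenol (per-methylated C–D–E–F–G pentamer with free OH on ring C C1), via dienylketene 21 (not isolated), via cyclohexadienone 22 (not isolated)
Conditions: degassed PhMe (0.01 M), 110 °C
Reagents that add atoms: none
Why: On heating, the strained C1–C4 bond of 20 should open in a conrotatory four-electron electrocyclic reaction to dienylketene 21; the C4 methoxy group, the stronger donor, turns outward, so the 1-methoxyvinyl group turns inward and ends cis to the ketene across the new C3=C4 bond. A six-electron disrotatory electrocyclisation then joins the ketene carbon (ring C C1) to the vinyl CH2 terminus (ring C C2), which closes ring C as a six-membered carbocycle (dienone 22), and enolisation of its CH2–C=O unit gives phenol 23. The closest known reaction type is the thermal ring expansion of squarate-derived 4-alkenyl-4-alkoxycyclobutenones to polyoxygenated phenols (Moore rearrangement). No stereocentre is formed, and the single racemic centre of 20 becomes sp2. The step needs torquoselectivity and site selectivity: the first is secured by the outward preference of the C4 alkoxy donor, the second by the fact that only the vinyl CH2 lies within reach of the ketene carbon, while the carbon bearing the ring D ether stays sp2 throughout.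

Step 11
Reactants: 23 2-(ArO)-3,4,5-trimethoxyphenol; 2 4-bromo-3,5-dimethoxybenzaldehyde
Product: 24 3,5-dimethoxy-4-[2-(ArO)-3,4,5-trimethoxyphenoxy]benzaldehyde
Conditions: CuI (20 mol %), picolinic acid (40 mol %), K3PO4, DMSO, 100 °C, Ar
Reagents that add atoms: none
Why: Ullmann-type etherification of the same kind as step 5 (phenol with one ortho aryloxy group, formyl-activated bromide), which introduces ring B through its C4.

Step 12
Reactants: 24 3,5-dimethoxy-4-[2-(ArO)-3,4,5-trimethoxyphenoxy]benzaldehyde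
Product: 26 3,5-dimethoxy-4-[2-(ArO)-3,4,5-trimethoxyphenoxy]phenol, via aryl formate 25 (not isolated)
Conditions: mCPBA, CH2Cl2, 0 °C → rt; then K2CO3 (cat.), MeOH, rt
Reagents that add atoms: mCPBA, OOC(=O)c1cccc(Cl)c1
Why: Baeyer–Villiger oxidation and formate methanolysis as in step 2; the aldehyde should react faster with the peracid than the fully etherified arene rings.

Step 13
Reactants: 26 3,5-dimethoxy-4-[2-(ArO)-3,4,5-trimethoxyphenoxy]phenol; 2 4-bromo-3,5-dimethoxybenzaldehyde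
Product: 27 4-{3,5-dimethoxy-4-[2-(ArO)-3,4,5-trimethoxyphenoxy]phenoxy}-3,5-dimethoxybenzaldehyde
Conditions: CuI (10 mol %), picolinic acid (20 mol %), K3PO4, DMSO, 90 °C, Ar
Reagents that add atoms: none
Why: Ullmann-type etherification of an unhindered phenol with the formyl-activated bromide as in step 1, which introduces ring A through its C4.

Step 14
Reactants: 27 4-{3,5-dimethoxy-4-[2-(ArO)-3,4,5-trimethoxyphenoxy]phenoxy}-3,5-dimethoxybenzaldehyde
Product: 29 4-{3,5-dimethoxy-4-[2-(ArO)-3,4,5-trimethoxyphenoxy]phenoxy}-3,5-dimethoxyphenol (hexadecamethyl ether of the target), via aryl formate 28 (not isolated)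
Conditions: mCPBA, CH2Cl2, 0 °C → rt; then K2CO3 (cat.), MeOH, rt
Reagents that add atoms: mCPBA, OOC(=O)c1cccc(Cl)c1
Why: Baeyer–Villiger oxidation and formate methanolysis as in step 2, which turns the formyl carbon of ring A into its C1 hydroxyl.

Step 15
Reactants: 29 hexadecamethyl ether of the target
Product: 30 CNP0351377.0
Conditions: BBr3 (excess), CH2Cl2, −78 °C → rt; then MeOH, H2O, under Ar
Reagents that add atoms: none
Why: Lewis-acid cleavage of aryl methyl ethers by bromide attack on the O-methyl carbon of the borate complexes, which should remove all sixteen methyl groups while leaving the diaryl ether bonds intact.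

**Compound list**

1 | 3,4,5-trimethoxyphenol | COc1cc(O)cc(OC)c1OC | starting material
2 | 4-bromo-3,5-dimethoxybenzaldehyde | COc1cc(C=O)cc(OC)c1Br | starting material
3 | 3,5-dimethoxy-4-(3,4,5-trimethoxyphenoxy)benzaldehyde | O=Cc1cc(OC)c(Oc2cc(OC)c(OC)c(OC)c2)c(OC)c1 | intermediate
4 | 3,5-dimethoxy-4-(3,4,5-trimethoxyphenoxy)phenyl formate | O=COc1cc(OC)c(Oc2cc(OC)c(OC)c(OC)c2)c(OC)c1 | intermediate
5 | 3,5-dimethoxy-4-(3,4,5-trimethoxyphenoxy)phenol | Oc1cc(OC)c(Oc2cc(OC)c(OC)c(OC)c2)c(OC)c1 | intermediate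
6 | 2-bromo-3,5-dimethoxybenzaldehyde | COc1cc(C=O)c(Br)c(OC)c1 | starting material
7 | 2-[3,5-dimethoxy-4-(3,4,5-trimethoxyphenoxy)phenoxy]-3,5-dimethoxybenzaldehyde | O=Cc1cc(OC)cc(OC)c1Oc1cc(OC)c(Oc2cc(OC)c(OC)c(OC)c2)c(OC)c1 | intermediate
8 | 2-[3,5-dimethoxy-4-(3,4,5-trimethoxyphenoxy)phenoxy]-3,5-dimethoxyphenyl formate | O=COc1cc(OC)cc(OC)c1Oc1cc(OC)c(Oc2cc(OC)c(OC)c(OC)c2)c(OC)c1 | intermediate
9 | 2-[3,5-dimethoxy-4-(3,4,5-trimethoxyphenoxy)phenoxy]-3,5-dimethoxyphenol | Oc1cc(OC)cc(OC)c1Oc1cc(OC)c(Oc2cc(OC)c(OC)c(OC)c2)c(OC)c1 | intermediate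
10 | 4-{2-[3,5-dimethoxy-4-(3,4,5-trimethoxyphenoxy)phenoxy]-3,5-dimethoxyphenoxy}-3,5-dimethoxybenzaldehyde | O=Cc1cc(OC)c(Oc2cc(OC)cc(OC)c2Oc2cc(OC)c(Oc3cc(OC)c(OC)c(OC)c3)c(OC)c2)c(OC)c1 | intermediate
11 | 4-{2-[3,5-dimethoxy-4-(3,4,5-trimethoxyphenoxy)phenoxy]-3,5-dimethoxyphenoxy}-3,5-dimethoxyphenyl formate | O=COc1cc(OC)c(Oc2cc(OC)cc(OC)c2Oc2cc(OC)c(Oc3cc(OC)c(OC)c(OC)c3)c(OC)c2)c(OC)c1 | intermediate
12 | 4-{2-[3,5-dimethoxy-4-(3,4,5-trimethoxyphenoxy)phenoxy]-3,5-dimethoxyphenoxy}-3,5-dimethoxyphenol (ArOH, per-methylated D–E–F–G phenol) | Oc1cc(OC)c(Oc2cc(OC)cc(OC)c2Oc2cc(OC)c(Oc3cc(OC)c(OC)c(OC)c3)c(OC)c2)c(OC)c1 | intermediate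
13 | squaric acid | OC1=C(O)C(=O)C1=O | starting material
14 | 3,4-dichlorocyclobut-3-ene-1,2-dione | ClC1=C(Cl)C(=O)C1=O | intermediate
15 | 3-chloro-4-methoxycyclobut-3-ene-1,2-dione | COC1=C(Cl)C(=O)C1=O | intermediate
16 | 3-(ArO)-4-methoxycyclobut-3-ene-1,2-dione | COC1=C(Oc2cc(OC)c(Oc3cc(OC)cc(OC)c3Oc3cc(OC)c(Oc4cc(OC)c(OC)c(OC)c4)c(OC)c3)c(OC)c2)C(=O)C1=O | intermediate
17 | methyl vinyl ether | C=COC | starting material
18 | 1-methoxyvinyllithium | [Li]C(=C)OC | intermediate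
19 | lithium 3-(ArO)-2-methoxy-1-(1-methoxyvinyl)-4-oxocyclobut-2-en-1-olate (racemic) | [Li+].[O-]C1(C(=C)OC)C(OC)=C(Oc2cc(OC)c(Oc3cc(OC)cc(OC)c3Oc3cc(OC)c(Oc4cc(OC)c(OC)c(OC)c4)c(OC)c3)c(OC)c2)C1=O | intermediate
20 | racemic 2-(ArO)-3,4-dimethoxy-4-(1-methoxyvinyl)cyclobut-2-en-1-one | C=C(OC)C1(OC)C(OC)=C(Oc2cc(OC)c(Oc3cc(OC)cc(OC)c3Oc3cc(OC)c(Oc4cc(OC)c(OC)c(OC)c4)c(OC)c3)c(OC)c2)C1=O | intermediate
21 | (3Z)-2-(ArO)-3,4,5-trimethoxyhexa-1,3,5-trien-1-one (dienylketene) | O=C=C(Oc1cc(OC)c(Oc2cc(OC)cc(OC)c2Oc2cc(OC)c(Oc3cc(OC)c(OC)c(OC)c3)c(OC)c2)c(OC)c1)/C(OC)=C(OC)\C(OC)=C | intermediate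
22 | 2-(ArO)-3,4,5-trimethoxycyclohexa-2,4-dien-1-one | O=C1CC(OC)=C(OC)C(OC)=C1Oc1cc(OC)c(Oc2cc(OC)cc(OC)c2Oc2cc(OC)c(Oc3cc(OC)c(OC)c(OC)c3)c(OC)c2)c(OC)c1 | intermediate
23 | 2-(ArO)-3,4,5-trimethoxyphenol (per-methylated C–D–E–F–G pentamer, free OH on ring C C1) | Oc1cc(OC)c(OC)c(OC)c1Oc1cc(OC)c(Oc2cc(OC)cc(OC)c2Oc2cc(OC)c(Oc3cc(OC)c(OC)c(OC)c3)c(OC)c2)c(OC)c1 | intermediate
24 | 3,5-dimethoxy-4-[2-(ArO)-3,4,5-trimethoxyphenoxy]benzaldehyde | O=Cc1cc(OC)c(Oc2cc(OC)c(OC)c(OC)c2Oc2cc(OC)c(Oc3cc(OC)cc(OC)c3Oc3cc(OC)c(Oc4cc(OC)c(OC)c(OC)c4)c(OC)c3)c(OC)c2)c(OC)c1 | intermediate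
25 | 3,5-dimethoxy-4-[2-(ArO)-3,4,5-trimethoxyphenoxy]phenyl formate | O=COc1cc(OC)c(Oc2cc(OC)c(OC)c(OC)c2Oc2cc(OC)c(Oc3cc(OC)cc(OC)c3Oc3cc(OC)c(Oc4cc(OC)c(OC)c(OC)c4)c(OC)c3)c(OC)c2)c(OC)c1 | intermediate
26 | 3,5-dimethoxy-4-[2-(ArO)-3,4,5-trimethoxyphenoxy]phenol | Oc1cc(OC)c(Oc2cc(OC)c(OC)c(OC)c2Oc2cc(OC)c(Oc3cc(OC)cc(OC)c3Oc3cc(OC)c(Oc4cc(OC)c(OC)c(OC)c4)c(OC)c3)c(OC)c2)c(OC)c1 | intermediate
27 | 4-{3,5-dimethoxy-4-[2-(ArO)-3,4,5-trimethoxyphenoxy]phenoxy}-3,5-dimethoxybenzaldehyde | O=Cc1cc(OC)c(Oc2cc(OC)c(Oc3cc(OC)c(OC)c(OC)c3Oc3cc(OC)c(Oc4cc(OC)cc(OC)c4Oc4cc(OC)c(Oc5cc(OC)c(OC)c(OC)c5)c(OC)c4)c(OC)c3)c(OC)c2)c(OC)c1 | intermediate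
28 | 4-{3,5-dimethoxy-4-[2-(ArO)-3,4,5-trimethoxyphenoxy]phenoxy}-3,5-dimethoxyphenyl formate | O=COc1cc(OC)c(Oc2cc(OC)c(Oc3cc(OC)c(OC)c(OC)c3Oc3cc(OC)c(Oc4cc(OC)cc(OC)c4Oc4cc(OC)c(Oc5cc(OC)c(OC)c(OC)c5)c(OC)c4)c(OC)c3)c(OC)c2)c(OC)c1 | intermediate
29 | 4-{3,5-dimethoxy-4-[2-(ArO)-3,4,5-trimethoxyphenoxy]phenoxy}-3,5-dimethoxyphenol (hexadecamethyl ether of the target) | Oc1cc(OC)c(Oc2cc(OC)c(Oc3cc(OC)c(OC)c(OC)c3Oc3cc(OC)c(Oc4cc(OC)cc(OC)c4Oc4cc(OC)c(Oc5cc(OC)c(OC)c(OC)c5)c(OC)c4)c(OC)c3)c(OC)c2)c(OC)c1 | intermediate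
30 | CNP0351377.0 | Oc1cc(O)c(Oc2cc(O)c(Oc3cc(O)c(O)c(O)c3Oc3cc(O)c(Oc4cc(O)cc(O)c4Oc4cc(O)c(Oc5cc(O)c(O)c(O)c5)c(O)c4)c(O)c3)c(O)c2)c(O)c1 | target

**Step count and risks**

Total step count: 15. Longest linear sequence: 14 steps (steps 1–6 and 8–15, from 1 to 30); step 7 is a one-step side branch.

The three steps most likely to fail:

Step 10. The dienylketene may be consumed before it electrocyclises, for instance by acylating the electron-rich ring D at the position ortho to the ether oxygen, by dimerising, or by capturing adventitious nucleophiles; the acid-labile enol ether may also be hydrolysed before ring opening. Fallback, setting out from 12 and coming back at 23: ring C would be taken from a purchased arene instead of being built. Phenol 12 would be coupled with commercial 2-bromo-3,4,5-trimethoxybenzaldehyde (CuI, picolinic acid, K3PO4, DMSO, 90 °C) to give 2-(ArO)-3,4,5-trimethoxybenzaldehyde F1. Baeyer–Villiger oxidation with mCPBA would give 2-(ArO)-3,4,5-trimethoxyphenyl formate F2, whose methanolysis (K2CO3, MeOH) gives 23.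

Step 9. The vinyllithium may add in part to the other carbonyl (regiochemical leakage that would place the ring D ether meta to the ring C hydroxyl), or may displace aryloxide by conjugate addition–elimination. Fallback, setting out from 14 and 12 and coming back at 20: the regiochemistry would be fixed by symmetry and by position instead of by donor strength.
- Dichloride 14 would be treated with two equivalents of 12 and i-Pr2NEt to give the symmetrical 3,4-bis(ArO)cyclobut-3-ene-1,2-dione F3, in which both carbonyls are equivalent.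
- Addition of 18 would give the lithium 2,3-bis(ArO)-1-(1-methoxyvinyl)-4-oxocyclobut-2-en-1-olate F4, and methyl triflate would then give racemic 2,3-bis(ArO)-4-methoxy-4-(1-methoxyvinyl)cyclobut-2-en-1-one F5.
- One equivalent of NaOMe in MeOH–THF at −40 °C should exchange only the aryloxy group on C3, the β-carbon of the enone, by addition–elimination; this gives 20 and returns one equivalent of 12.

Step 11. The coupling joins a phenoxide flanked by a bulky aryloxy group to a bromide flanked by two methoxy groups, so it may be slow, with protodebromination of 2 and copper-mediated oxidation of the very electron-rich ring C competing. Fallback, setting out from 23 and coming back at the target 30: the polarity of the union would be reversed and rings A and B brought in as one piece under palladium catalysis.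
- Commercial 4-bromo-2,6-dimethoxyphenol would be benzylated (BnBr, K2CO3, DMF) to 2-(benzyloxy)-5-bromo-1,3-dimethoxybenzene F6.
- F6 would be coupled with commercial 2,4,6-trimethoxyphenol (CuI, picolinic acid, K3PO4, DMSO) to give 2-[4-(benzyloxy)-3,5-dimethoxyphenoxy]-1,3,5-trimethoxybenzene F7.
- Hydrogenolysis (H2, Pd/C, EtOAc) would give 2,6-dimethoxy-4-(2,4,6-trimethoxyphenoxy)phenol F8.
- Phenol 23 would be converted with C4F9SO2F and Et3N into 2-(ArO)-3,4,5-trimethoxyphenyl nonafluorobutane-1-sulfonate F9.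
- F9 and F8 would be coupled with Pd(OAc)2, 2-di-tert-butylphosphino-2',4',6'-triisopropylbiphenyl and K3PO4 in toluene at 100 °C to give the heptadecamethyl ether of the target F10.
- BBr3 then converts F10 into 30.

**Further compounds**

F1 | step 10 | 2-(ArO)-3,4,5-trimethoxybenzaldehyde | O=Cc1cc(OC)c(OC)c(OC)c1Oc1cc(OC)c(Oc2cc(OC)cc(OC)c2Oc2cc(OC)c(Oc3cc(OC)c(OC)c(OC)c3)c(OC)c2)c(OC)c1
F2 | step 10 | 2-(ArO)-3,4,5-trimethoxyphenyl formate | O=COc1cc(OC)c(OC)c(OC)c1Oc1cc(OC)c(Oc2cc(OC)cc(OC)c2Oc2cc(OC)c(Oc3cc(OC)c(OC)c(OC)c3)c(OC)c2)c(OC)c1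
F3 | step 9 | 3,4-bis(ArO)cyclobut-3-ene-1,2-dione | O=C1C(=O)C(Oc2cc(OC)c(Oc3cc(OC)cc(OC)c3Oc3cc(OC)c(Oc4cc(OC)c(OC)c(OC)c4)c(OC)c3)c(OC)c2)=C1Oc1cc(OC)c(Oc2cc(OC)cc(OC)c2Oc2cc(OC)c(Oc3cc(OC)c(OC)c(OC)c3)c(OC)c2)c(OC)c1
F4 | step 9 | lithium 2,3-bis(ArO)-1-(1-methoxyvinyl)-4-oxocyclobut-2-en-1-olate (racemic) | [Li+].[O-]C1(C(=C)OC)C(Oc2cc(OC)c(Oc3cc(OC)cc(OC)c3Oc3cc(OC)c(Oc4cc(OC)c(OC)c(OC)c4)c(OC)c3)c(OC)c2)=C(Oc2cc(OC)c(Oc3cc(OC)cc(OC)c3Oc3cc(OC)c(Oc4cc(OC)c(OC)c(OC)c4)c(OC)c3)c(OC)c2)C1=O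
F5 | step 9 | racemic 2,3-bis(ArO)-4-methoxy-4-(1-methoxyvinyl)cyclobut-2-en-1-one | C=C(OC)C1(OC)C(Oc2cc(OC)c(Oc3cc(OC)cc(OC)c3Oc3cc(OC)c(Oc4cc(OC)c(OC)c(OC)c4)c(OC)c3)c(OC)c2)=C(Oc2cc(OC)c(Oc3cc(OC)cc(OC)c3Oc3cc(OC)c(Oc4cc(OC)c(OC)c(OC)c4)c(OC)c3)c(OC)c2)C1=O
F6 | step 11 | 2-(benzyloxy)-5-bromo-1,3-dimethoxybenzene | COc1cc(Br)cc(OC)c1OCc1ccccc1
F7 | step 11 | 2-[4-(benzyloxy)-3,5-dimethoxyphenoxy]-1,3,5-trimethoxybenzene | COc1cc(OC)c(Oc2cc(OC)c(OCc3ccccc3)c(OC)c2)c(OC)c1
F8 | step 11 | 2,6-dimethoxy-4-(2,4,6-trimethoxyphenoxy)phenol | COc1cc(OC)c(Oc2cc(OC)c(O)c(OC)c2)c(OC)c1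
F9 | step 11 | 2-(ArO)-3,4,5-trimethoxyphenyl nonafluorobutane-1-sulfonate | O=S(=O)(Oc1cc(OC)c(OC)c(OC)c1Oc1cc(OC)c(Oc2cc(OC)cc(OC)c2Oc2cc(OC)c(Oc3cc(OC)c(OC)c(OC)c3)c(OC)c2)c(OC)c1)C(F)(F)C(F)(F)C(F)(F)C(F)(F)F
F10 | step 11 | heptadecamethyl ether of the target | COc1cc(OC)c(Oc2cc(OC)c(Oc3cc(OC)c(OC)c(OC)c3Oc3cc(OC)c(Oc4cc(OC)cc(OC)c4Oc4cc(OC)c(Oc5cc(OC)c(OC)c(OC)c5)c(OC)c4)c(OC)c3)c(OC)c2)c(OC)c1
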